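**Plan**
- Retrosynthesis, in order: (i) cut the ring bond between the methylidene-bearing ring carbon and the adjacent carbinol carbon; (ii) cut the isovalerate C–O and acid-protecting C–O bonds, which arise from one γ-lactone used as a temporary ring; (iii) cut the trisubstituted C=C (Horner–Wadsworth–Emmons); (iv) cut the CH2–C(α) bond (epoxide opening).
- Enabling feature: in the 11-membered carbocycle a C(=CH2) carbon sits directly beside the secondary carbinol carbon. This 2-methylidene-1-ol unit is what a terminal alkyne gives when its internal carbon adds reductively to an aldehyde; the cis ring enoate and the gem-dimethyl carbon fold the open chain for closure.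
- Forward: C5 gem-dimethyl diol → aldehyde → terminal epoxide → α-phosphono-γ-lactone → E-alkylidene lactone carrying the alkyne → PMB ester/isovalerate → ynal → 11-membered ring (the only ring, formed last) → two deprotections.
- Stereochemistry: the acyloxy carbon (S) comes from hydrolytic kinetic resolution of the epoxide; the E enoate from the olefination; the carbinol carbon (S) from the ring-closing step.

Key step: step 11

Remark: step 11 is written for whichever enantiomer of the carbene ligand is matched to the (S)-acyloxy substrate and delivers the (6S) centre of 18; the choice is fixed in a first screen.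

**Step 1**
Reactants: 1 3,3-dimethylpentane-1,5-diol
Product: 2 5-[(tert-butyldimethylsilyl)oxy]-3,3-dimethylpentan-1-ol
Conditions: NaH (1.0 equiv), THF, rt; then TBSCl (1.0 equiv)
Reagents that add atoms: tert-butyldimethylsilyl chloride, CC(C)(C)[Si](C)(C)Cl
Why: Monosilylation of a symmetrical diol through its sparingly soluble monosodium alkoxide (O-silylation), which should stop after one hydroxyl; no stereocentre is involved.

**Step 2**
Reactants: 2 5-[(tert-butyldimethylsilyl)oxy]-3,3-dimethylpentan-1-ol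
Product: 3 5-[(tert-butyldimethylsilyl)oxy]-3,3-dimethylpentanal
Conditions: TEMPO (cat.), PhI(OAc)2, CH2Cl2, rt
Reagents that add atoms: none
Why: Oxoammonium (TEMPO) oxidation of a primary alcohol stops at the aldehyde and leaves the silyl ether untouched.

**Step 3**
Reactants: 3 5-[(tert-butyldimethylsilyl)oxy]-3,3-dimethylpentanal
Product: 4 rac-tert-butyl{[3,3-dimethyl-4-(oxiran-2-yl)butyl]oxy}dimethylsilane
Conditions: Me3S+ I−, n-BuLi, THF, −10 °C to rt
Reagents that add atoms: trimethylsulfonium iodide, C[S+](C)C.[I-]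
Why: Corey–Chaykovsky epoxidation, in which the sulfonium ylide adds to the aldehyde and the betaine closes to the terminal epoxide; the new centre is racemic at this stage.

**Step 4**
Reactants: 4 rac-tert-butyl{[3,3-dimethyl-4-(oxiran-2-yl)butyl]oxy}dimethylsilane
Product: 5 tert-butyl({3,3-dimethyl-4-[(2S)-oxiran-2-yl]butyl}oxy)dimethylsilane
Conditions: (S,S)-(salen)Co(OAc) (trivalent cobalt, 0.5 mol %), H2O (0.55 equiv), THF, 0 °C to rt
Reagents that add atoms: none
Why: Jacobsen hydrolytic kinetic resolution, in which the (S,S)-catalyst should hydrolyse the (R)-epoxide selectively and leave the (S)-epoxide, fixing the acyloxy-bearing stereocentre of the target.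

**Step 5**
Reactants: 5 tert-butyl({3,3-dimethyl-4-[(2S)-oxiran-2-yl]butyl}oxy)dimethylsilane; 6 triethyl phosphonoacetate
Product: 8 diethyl {(5S)-5-[4-((tert-butyldimethylsilyl)oxy)-2,2-dimethylbutyl]-2-oxooxolan-3-yl}phosphonate, via open-chain γ-hydroxy phosphonoester 7 (not isolated)
Conditions: NaOEt (1.1 equiv), EtOH, reflux; AcOH work-up
Reagents that add atoms: none
Why: The stabilised phosphonoacetate carbanion opens the epoxide at its unhindered CH2 (SN2, stereocentre untouched) and the alkoxide lactonises onto the ethyl ester, giving a lactone that serves as a temporary ring masking acid and alcohol; the α-centre is epimeric and is destroyed in step 7.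

**Step 6**
Reactants: 9 pent-4-yn-1-ol
Product: 10 pent-4-ynal
Conditions: TEMPO (cat.), PhI(OAc)2, CH2Cl2, rt; used as a solution
Reagents that add atoms: none
Why: Oxoammonium oxidation of the primary alcohol to the volatile aldehyde without touching the terminal alkyne.

**Step 7**
Reactants: 8 diethyl {(5S)-5-[4-((tert-butyldimethylsilyl)oxy)-2,2-dimethylbutyl]-2-oxooxolan-3-yl}phosphonate; 10 pent-4-ynal
Product: 11 (3E,5S)-5-{4-[(tert-butyldimethylsilyl)oxy]-2,2-dimethylbutyl}-3-(pent-4-yn-1-ylidene)oxolan-2-one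
Conditions: KOtBu (1.0 equiv), THF, 0 °C to rt
Reagents that add atoms: none
Why: Horner–Wadsworth–Emmons olefination of the lactone phosphonate should place the new chain trans to the lactone carbonyl (E, the enoate geometry of the target) under thermodynamic control of the addition; a minor Z isomer would be removed by chromatography.

**Step 8**
Reactants: 11 (3E,5S)-5-{4-[(tert-butyldimethylsilyl)oxy]-2,2-dimethylbutyl}-3-(pent-4-yn-1-ylidene)oxolan-2-one; 12 3-methylbutanoic anhydride
Product: 15 4-methoxybenzyl (2E)-2-{(2S)-6-[(tert-butyldimethylsilyl)oxy]-4,4-dimethyl-2-[(3-methylbutanoyl)oxy]hexyl}hept-2-en-6-ynoate, via potassium γ-hydroxy carboxylate 13 (not isolated), via γ-hydroxy PMB ester 14 (not isolated)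
Conditions: KOH (1.05 equiv), THF/H2O, rt; evaporate, toluene azeotrope; PMBCl, NaI (cat.), DMF, rt; then 12, Et3N, DMAP (cat.), 0 °C
Reagents that add atoms: potassium hydroxide, [K+].[OH-]; 4-methoxybenzyl chloride, COc1ccc(CCl)cc1
Why: Saponification opens the lactone, the carboxylate is O-alkylated (SN2) and the free secondary alcohol is acylated at once under DMAP catalysis before it can relactonise (which would only return 11); no bond to the stereocentre is broken.

**Step 9**
Reactants: 15 4-methoxybenzyl (2E)-2-{(2S)-6-[(tert-butyldimethylsilyl)oxy]-4,4-dimethyl-2-[(3-methylbutanoyl)oxy]hexyl}hept-2-en-6-ynoate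
Product: 16 4-methoxybenzyl (2E)-2-{(2S)-6-hydroxy-4,4-dimethyl-2-[(3-methylbutanoyl)oxy]hexyl}hept-2-en-6-ynoate
Conditions: HF·pyridine, pyridine, THF, 0 °C to rt
Reagents that add atoms: none
Why: Buffered fluoride cleaves the primary silyl ether; both esters and the alkyne are inert to it.

**Step 10**
Reactants: 16 4-methoxybenzyl (2E)-2-{(2S)-6-hydroxy-4,4-dimethyl-2-[(3-methylbutanoyl)oxy]hexyl}hept-2-en-6-ynoate
Product: 17 4-methoxybenzyl (2E)-2-{(2S)-4,4-dimethyl-2-[(3-methylbutanoyl)oxy]-6-oxohexyl}hept-2-en-6-ynoate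
Conditions: TEMPO (cat.), PhI(OAc)2, CH2Cl2, rt
Reagents that add atoms: none
Why: Oxoammonium oxidation of the primary alcohol to the aldehyde under neutral conditions that spare the esters, the enoate and the alkyne.

**Step 11**
Reactants: 17 4-methoxybenzyl (2E)-2-{(2S)-4,4-dimethyl-2-[(3-methylbutanoyl)oxy]-6-oxohexyl}hept-2-en-6-ynoate
Product: 18 4-methoxybenzyl (1E,6S,10S)-8,8-dimethyl-5-methylidene-10-[(3-methylbutanoyl)oxy]-6-[(triisopropylsilyl)oxy]cycloundec-1-ene-1-carboxylate
Conditions: Ni(cod)2 (zerovalent nickel, 20 mol %), trans-1,3-bis(2,6-diisopropylphenyl)-4,5-diphenyl-4,5-dihydroimidazolium chloride (20 mol %, enantiomer matched to 17), KOtBu (20 mol %), i-Pr3SiH (3 equiv), THF, rt, syringe-pump addition of 17 to 0.005 M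
Reagents that add atoms: triisopropylsilane, CC(C)[SiH](C(C)C)C(C)C
Why: Zerovalent nickel bearing the bulky carbene binds the aldehyde and the terminal alkyne and couples them oxidatively to an oxanickelacyclopentene; σ-bond metathesis with the silane then silylates the oxygen and C–H reductive elimination releases the product (nickel-catalysed reductive alkyne–aldehyde coupling, known in macrocyclising form for terminal ynals). The 11-membered carbocycle closes in the exo mode at the internal alkyne carbon (11-exo-dig), which leaves the terminal carbon as the exocyclic methylidene. The regioselectivity needed (internal versus terminal alkyne carbon, that is 11- versus 12-membered ring) is secured by the large carbene, which keeps the small CH terminus next to nickel and turns the tethered carbon toward the aldehyde. The new (S)-carbinol centre is set when the aldehyde face is chosen in the oxidative cyclisation; the control elements are the ring conformation of the transition state (restricted by the cis ring enoate, the gem-dimethyl carbon and the (S)-acyloxy group) and the enantiopure C2-symmetric carbene as matched partner. Chemoselectivity for the aldehyde over the esters and the hindered trisubstituted enoate follows from the much stronger binding of an aldehyde to nickel, and slow addition at high dilution holds back alkyne oligomerisation.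

**Step 12**
Reactants: 18 4-methoxybenzyl (1E,6S,10S)-8,8-dimethyl-5-methylidene-10-[(3-methylbutanoyl)oxy]-6-[(triisopropylsilyl)oxy]cycloundec-1-ene-1-carboxylate
Product: 19 (1E,6S,10S)-8,8-dimethyl-5-methylidene-10-[(3-methylbutanoyl)oxy]-6-[(triisopropylsilyl)oxy]cycloundec-1-ene-1-carboxylic acid
Conditions: TFA, anisole, CH2Cl2, 0 °C
Reagents that add atoms: none
Why: Acidolysis of the PMB ester through the stabilised benzylic cation, trapped by anisole; the triisopropylsilyl ether, the isovalerate and the alkenes should survive brief exposure at 0 °C.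

**Step 13**
Reactants: 19 (1E,6S,10S)-8,8-dimethyl-5-methylidene-10-[(3-methylbutanoyl)oxy]-6-[(triisopropylsilyl)oxy]cycloundec-1-ene-1-carboxylic acid
Product: 20 (1E,6S,10S)-6-hydroxy-8,8-dimethyl-5-methylidene-10-[(3-methylbutanoyl)oxy]cycloundec-1-ene-1-carboxylic acid
Conditions: TBAF, AcOH, THF, 0 °C to rt
Reagents that add atoms: none
Why: Fluoride-mediated Si–O cleavage frees the allylic alcohol, and the acetic acid buffer protects the isovalerate from hydrolysis or migration.

**Compound list**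
1 | 3,3-dimethylpentane-1,5-diol | OCCC(C)(C)CCO | starting material
2 | 5-[(tert-butyldimethylsilyl)oxy]-3,3-dimethylpentan-1-ol | CC(C)(C)[Si](C)(C)OCCC(C)(C)CCO | intermediate
3 | 5-[(tert-butyldimethylsilyl)oxy]-3,3-dimethylpentanal | CC(C)(C)[Si](C)(C)OCCC(C)(C)CC=O | intermediate
4 | rac-tert-butyl{[3,3-dimethyl-4-(oxiran-2-yl)butyl]oxy}dimethylsilane | CC(C)(C)[Si](C)(C)OCCC(C)(C)CC1CO1 | intermediate
5 | tert-butyl({3,3-dimethyl-4-[(2S)-oxiran-2-yl]butyl}oxy)dimethylsilane | CC(C)(C)[Si](C)(C)OCCC(C)(C)C[C@H]1CO1 | intermediate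
6 | triethyl phosphonoacetate | CCOC(=O)CP(=O)(OCC)OCC | starting material
7 | ethyl (4S)-8-[(tert-butyldimethylsilyl)oxy]-2-(diethoxyphosphoryl)-4-hydroxy-6,6-dimethyloctanoate (C2 epimers) | CCOC(=O)C(P(=O)(OCC)OCC)C[C@@H](O)CC(C)(C)CCO[Si](C)(C)C(C)(C)C | intermediate
8 | diethyl {(5S)-5-[4-((tert-butyldimethylsilyl)oxy)-2,2-dimethylbutyl]-2-oxooxolan-3-yl}phosphonate (C3 epimers) | CCOP(=O)(OCC)C1C[C@H](CC(C)(C)CCO[Si](C)(C)C(C)(C)C)OC1=O | intermediate
9 | pent-4-yn-1-ol | C#CCCCO | starting material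
10 | pent-4-ynal | C#CCCC=O | intermediate
11 | (3E,5S)-5-{4-[(tert-butyldimethylsilyl)oxy]-2,2-dimethylbutyl}-3-(pent-4-yn-1-ylidene)oxolan-2-one | C#CCC/C=C1\C[C@H](CC(C)(C)CCO[Si](C)(C)C(C)(C)C)OC1=O | intermediate
12 | 3-methylbutanoic anhydride | CC(C)CC(=O)OC(=O)CC(C)C | starting material
13 | potassium (2E)-2-{(2S)-6-[(tert-butyldimethylsilyl)oxy]-2-hydroxy-4,4-dimethylhexyl}hept-2-en-6-ynoate | C#CCC/C=C(/C(=O)[O-])C[C@@H](O)CC(C)(C)CCO[Si](C)(C)C(C)(C)C.[K+] | intermediate
14 | 4-methoxybenzyl (2E)-2-{(2S)-6-[(tert-butyldimethylsilyl)oxy]-2-hydroxy-4,4-dimethylhexyl}hept-2-en-6-ynoate | C#CCC/C=C(/C(=O)OCc1ccc(OC)cc1)C[C@@H](O)CC(C)(C)CCO[Si](C)(C)C(C)(C)C | intermediate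
15 | 4-methoxybenzyl (2E)-2-{(2S)-6-[(tert-butyldimethylsilyl)oxy]-4,4-dimethyl-2-[(3-methylbutanoyl)oxy]hexyl}hept-2-en-6-ynoate | C#CCC/C=C(/C(=O)OCc1ccc(OC)cc1)C[C@@H](OC(=O)CC(C)C)CC(C)(C)CCO[Si](C)(C)C(C)(C)C | intermediate
16 | 4-methoxybenzyl (2E)-2-{(2S)-6-hydroxy-4,4-dimethyl-2-[(3-methylbutanoyl)oxy]hexyl}hept-2-en-6-ynoate | C#CCC/C=C(/C(=O)OCc1ccc(OC)cc1)C[C@@H](OC(=O)CC(C)C)CC(C)(C)CCO | intermediate
17 | 4-methoxybenzyl (2E)-2-{(2S)-4,4-dimethyl-2-[(3-methylbutanoyl)oxy]-6-oxohexyl}hept-2-en-6-ynoate | C#CCC/C=C(/C(=O)OCc1ccc(OC)cc1)C[C@@H](OC(=O)CC(C)C)CC(C)(C)CC=O | intermediate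
18 | 4-methoxybenzyl (1E,6S,10S)-8,8-dimethyl-5-methylidene-10-[(3-methylbutanoyl)oxy]-6-[(triisopropylsilyl)oxy]cycloundec-1-ene-1-carboxylate | C=C1CC/C=C(/C(=O)OCc2ccc(OC)cc2)C[C@@H](OC(=O)CC(C)C)CC(C)(C)C[C@@H]1O[Si](C(C)C)(C(C)C)C(C)C | intermediate
19 | (1E,6S,10S)-8,8-dimethyl-5-methylidene-10-[(3-methylbutanoyl)oxy]-6-[(triisopropylsilyl)oxy]cycloundec-1-ene-1-carboxylic acid | C=C1CC/C=C(/C(=O)O)C[C@@H](OC(=O)CC(C)C)CC(C)(C)C[C@@H]1O[Si](C(C)C)(C(C)C)C(C)C | intermediate
20 | (1E,6S,10S)-6-hydroxy-8,8-dimethyl-5-methylidene-10-[(3-methylbutanoyl)oxy]cycloundec-1-ene-1-carboxylic acid | C=C1CC/C=C(/C(=O)O)C[C@@H](OC(=O)CC(C)C)CC(C)(C)C[C@@H]1O | target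

Total step count: 13. Longest linear sequence: 12 (steps 1–5 and 7–13; step 6 is a one-step side branch).

**Steps most likely to fail**

1. Step 11. The C–C bond may form at the terminal alkyne carbon (12-membered endo closure), the facial selectivity at the aldehyde may be weak, or the alkyne may oligomerise intermolecularly. The fallback sets out from 15 and comes back at 18. The terminal alkyne of 15 is haloborated with B-iodo-9-borabicyclo[3.3.1]nonane (CH2Cl2/hexane, −20 °C) to the (Z)-2-iodoalkenylborane F1 (not isolated), which AcOH protonolyses to the 2-iodo-1-alkene F2. HF·pyridine gives the primary alcohol F3 and TEMPO/PhI(OAc)2 the iodo aldehyde F4. A Nozaki–Hiyama–Kishi macrocyclisation (CrCl2, NiCl2 cat., chiral oxazoline–sulfonamide ligand, proton sponge, MeCN/THF, high dilution) then closes the same bond. Its regiochemistry is fixed by the carbon–iodine bond and the carbinol configuration is set by the chiral chromium complex, giving the free allylic alcohol F5. TIPSOTf/2,6-lutidine converts F5 into 18.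

2. Step 8. The γ-hydroxy ester may relactonise before the alcohol is acylated. The fallback sets out from 11 and comes back at 15, carrying the carboxyl carbon at the alcohol level so that no γ-hydroxy ester ever exists. i-Bu2AlH (CH2Cl2, −78 to 0 °C) reduces the lactone to the allylic diol F6. TESCl/imidazole at −78 °C silylates only the primary allylic hydroxyl, giving the mono-triethylsilyl ether F7, and 12/DMAP acylates the secondary alcohol to the isovalerate F8. Swern oxidation converts the primary allylic triethylsilyl ether directly into the enal F9. Pinnick oxidation (NaClO2, NaH2PO4, 2-methyl-2-butene, t-BuOH/H2O) gives the acid F10, and PMBCl/KHCO3/DMF gives 15.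

3. Step 7. E selectivity may erode in the olefination; one step earlier, in step 5, phosphoryl transfer to the alkoxide may compete with lactonisation. The fallback sets out from 5 and comes back at 11, bypassing step 5 as well. Sodium diethyl malonate (NaOEt, EtOH, reflux) opens 5 to the hydroxy malonate F11 (not isolated), which lactonises to the α-ethoxycarbonyl lactone F12. LiCl in wet DMSO at 140 °C decarboxylates it to the γ-lactone F13. LiN(i-Pr)2 (THF, −78 °C) followed by 10 gives the aldol F14. MsCl/Et3N gives the mesylate F15 (not isolated), and DBU eliminates it by E1cB to the thermodynamically preferred E-alkylidene lactone 11.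

**Further compounds**
F1 | step 11 | 4-methoxybenzyl (2E,6Z)-7-(9-borabicyclo[3.3.1]nonan-9-yl)-2-{(2S)-6-[(tert-butyldimethylsilyl)oxy]-4,4-dimethyl-2-[(3-methylbutanoyl)oxy]hexyl}-6-iodohepta-2,6-dienoate | I/C(CC/C=C(/C(=O)OCc1ccc(OC)cc1)C[C@@H](OC(=O)CC(C)C)CC(C)(C)CCO[Si](C)(C)C(C)(C)C)=C\B1C2CCCC1CCC2
F2 | step 11 | 4-methoxybenzyl (2E)-2-{(2S)-6-[(tert-butyldimethylsilyl)oxy]-4,4-dimethyl-2-[(3-methylbutanoyl)oxy]hexyl}-6-iodohepta-2,6-dienoate | C=C(I)CC/C=C(/C(=O)OCc1ccc(OC)cc1)C[C@@H](OC(=O)CC(C)C)CC(C)(C)CCO[Si](C)(C)C(C)(C)C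
F3 | step 11 | 4-methoxybenzyl (2E)-2-{(2S)-6-hydroxy-4,4-dimethyl-2-[(3-methylbutanoyl)oxy]hexyl}-6-iodohepta-2,6-dienoate | C=C(I)CC/C=C(/C(=O)OCc1ccc(OC)cc1)C[C@@H](OC(=O)CC(C)C)CC(C)(C)CCO
F4 | step 11 | 4-methoxybenzyl (2E)-2-{(2S)-4,4-dimethyl-2-[(3-methylbutanoyl)oxy]-6-oxohexyl}-6-iodohepta-2,6-dienoate | C=C(I)CC/C=C(/C(=O)OCc1ccc(OC)cc1)C[C@@H](OC(=O)CC(C)C)CC(C)(C)CC=O
F5 | step 11 | 4-methoxybenzyl (1E,6S,10S)-6-hydroxy-8,8-dimethyl-5-methylidene-10-[(3-methylbutanoyl)oxy]cycloundec-1-ene-1-carboxylate | C=C1CC/C=C(/C(=O)OCc2ccc(OC)cc2)C[C@@H](OC(=O)CC(C)C)CC(C)(C)C[C@@H]1O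
F6 | step 8 | (2E)-2-{(2S)-6-[(tert-butyldimethylsilyl)oxy]-2-hydroxy-4,4-dimethylhexyl}hept-2-en-6-yn-1-ol | C#CCC/C=C(/CO)C[C@@H](O)CC(C)(C)CCO[Si](C)(C)C(C)(C)C
F7 | step 8 | (2E)-2-{(2S)-6-[(tert-butyldimethylsilyl)oxy]-2-hydroxy-4,4-dimethylhexyl}hept-2-en-6-yn-1-yl triethylsilyl ether | C#CCC/C=C(/CO[Si](CC)(CC)CC)C[C@@H](O)CC(C)(C)CCO[Si](C)(C)C(C)(C)C
F8 | step 8 | (2E)-2-{(2S)-6-[(tert-butyldimethylsilyl)oxy]-4,4-dimethyl-2-[(3-methylbutanoyl)oxy]hexyl}hept-2-en-6-yn-1-yl triethylsilyl ether | C#CCC/C=C(/CO[Si](CC)(CC)CC)C[C@@H](OC(=O)CC(C)C)CC(C)(C)CCO[Si](C)(C)C(C)(C)C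
F9 | step 8 | (2E)-2-{(2S)-6-[(tert-butyldimethylsilyl)oxy]-4,4-dimethyl-2-[(3-methylbutanoyl)oxy]hexyl}hept-2-en-6-ynal | C#CCC/C=C(/C=O)C[C@@H](OC(=O)CC(C)C)CC(C)(C)CCO[Si](C)(C)C(C)(C)C
F10 | step 8 | (2E)-2-{(2S)-6-[(tert-butyldimethylsilyl)oxy]-4,4-dimethyl-2-[(3-methylbutanoyl)oxy]hexyl}hept-2-en-6-ynoic acid | C#CCC/C=C(/C(=O)O)C[C@@H](OC(=O)CC(C)C)CC(C)(C)CCO[Si](C)(C)C(C)(C)C
F11 | step 7 | diethyl 2-{(2R)-6-[(tert-butyldimethylsilyl)oxy]-2-hydroxy-4,4-dimethylhexyl}propanedioate | CCOC(=O)C(C(=O)OCC)C[C@@H](O)CC(C)(C)CCO[Si](C)(C)C(C)(C)C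
F12 | step 7 | ethyl (5R)-5-{4-[(tert-butyldimethylsilyl)oxy]-2,2-dimethylbutyl}-2-oxooxolane-3-carboxylate (C3 epimers) | CCOC(=O)C1C[C@H](CC(C)(C)CCO[Si](C)(C)C(C)(C)C)OC1=O
F13 | step 7 | (5R)-5-{4-[(tert-butyldimethylsilyl)oxy]-2,2-dimethylbutyl}oxolan-2-one | O=C1CC[C@H](CC(C)(C)CCO[Si](C)(C)C(C)(C)C)O1
F14 | step 7 | (5R)-5-{4-[(tert-butyldimethylsilyl)oxy]-2,2-dimethylbutyl}-3-(1-hydroxypent-4-yn-1-yl)oxolan-2-one (diastereomers) | C#CCCC(O)C1C[C@H](CC(C)(C)CCO[Si](C)(C)C(C)(C)C)OC1=O
F15 | step 7 | 1-[(5R)-5-{4-[(tert-butyldimethylsilyl)oxy]-2,2-dimethylbutyl}-2-oxooxolan-3-yl]pent-4-yn-1-yl methanesulfonate (diastereomers) | C#CCCC(OS(C)(=O)=O)C1C[C@H](CC(C)(C)CCO[Si](C)(C)C(C)(C)C)OC1=O
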